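# Proposed synthesis of CNP0270681.0 (hexameric fuhalol-type phlorotannin, C36H26O20)

Conventions: rings A–F follow the SMILES from left to right. In ring C, C1 carries the oxygen to ring B, C2 the oxygen to ring D, C3–C5 the three OH and C6 the only H. In the other rings the "inner" carbon is the oxygen-bearing carbon between two oxygenated carbons; the "outer" carbon is the oxygen-bearing carbon para to it, between two CH.

## The problem

- The target (17) is six benzene rings in a row, joined only by five diaryl ether oxygens, with fifteen free phenolic OH and no inter-ring C–C bond.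
- It has no stereocentre and no configurationally stable axis. The task is one of connectivity and of telling twenty oxygens apart.
- Four ethers (A–B, B–C, D–E, E–F) leave an inner carbon, the worst case for any aryl–O coupling. The fifth (C2–O–ring D) sits on the pentaoxygenated ring C, ortho to the B–O–C ether and next to C3–OH.
- Every ring is a phloroglucinol- or pyrogallol-type arene. Carbon attack (biaryl formation) and over-oxidation threaten any oxidative or electrophilic step, and the free product will not stand air with base, so the OH groups must be freed last.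
- The feature that opens the problem: rings A–B–C and D–E–F are the same triaryl diether (outer-OH trioxyphenyl – O – dioxy-1,4-phenylene – O – 3,4,5-trioxyphenyl). The hexamer is two copies of it joined by one bond, from the outer oxygen of ring D to C2 of ring C.
- That carbon is a free CH of a pyrogallol ring. C3–OH/C4–OH of ring C form a catechol that can be dehydrogenated to an o-quinone, whose free ring carbons are electrophilic. Because C3, C4 and C5 all end as OH, the two free carbons C2 and C6 of ring C are equivalent in the final product.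

## Retrosynthesis

**17 ⇒ 16 ⇒ 15 (protecting groups).** Eleven O–CH3 bonds are cut, and one stage earlier two O–CH2Ph bonds. Methyl is the permanent group because the ring building block 5 is bought with it and it survives copper, peracid and Ag2O. Benzyl is used only on the one catechol that must be released without touching methyl. The same two benzyls sit on ring F of 15 and are removed by hydrogenolysis (15 → 16) before the Lewis acid, so that no benzyl electrophile meets the free polyphenol. The forward reaction asks for exhaustive BBr3 demethylation of 16.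

**15 ⇒ 14 + 11 (key cut, C of ring C–O of ring D).** Cutting any other ether gives two unequal fragments. This cut gives two fragments with the same trimer skeleton, each half the size of the target. The forward reaction is O-attack of the phenoxide of 11 on a free ring carbon of o-quinone 14, followed by enolisation to catechol 15. It copies the presumed biosynthetic oxidative C–O coupling at a pyrogallol ring.

**14 ⇒ 13 ⇒ 12 ⇒ 11 (making the two halves different).** The electrophile is the nucleophile after three routine operations. The outer OH of ring A is capped as methyl (12) so that it cannot compete as nucleophile, the two benzyls are hydrogenolysed to free the ring C catechol (13), and the catechol is dehydrogenated to 14. Nothing new has to be built for the second half.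

**11 ⇒ 9 ⇒ 8 + 5 and 8 ⇒ 6 ⇒ 4 + 5 (the trimer).** Each inner-carbon–O bond is cut to an outer phenol and the bromoaldehyde 5. The formyl group of 5 has two roles: it activates the hindered C–Br between two methoxy groups, and after Baeyer–Villiger oxidation (9 → 11, 6 → 8) it becomes the outer OH that is the nucleophile for the next cycle. The opposite polarity would pair a hindered 2,6-dimethoxyphenol with an unactivated bromide and needs an extra deprotection per ring.

**4 ⇒ 2 ⇒ 1.** The first phenol 4 comes from commercial 5-hydroxyvanillin 1 by benzylation (2) and the same formyl-to-hydroxyl oxidation. Its 3,4-bis(benzyloxy)-5-methoxy pattern is what later releases the ring C catechol.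

## Roads not taken

**Alternative 1:** the obvious route cuts all five ethers one at a time (Ullmann coupling with methyl-protected monomers, then global demethylation).
- Ring C would enter as a linchpin A1 (bromide para to formyl, benzyl on the C1 oxygen). An all-methyl trimer phenol A2 would be coupled with A1, followed by Baeyer–Villiger oxidation, methylation, debenzylation and two more coupling/oxidation cycles with 5, ending in the permethylated hexamer A3.
- This is at least fourteen steps in one line plus a separate multistep preparation of A1.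
- The repeat A–B–C = D–E–F is built twice by hand.
- The coupling at ring C is no easier than anywhere else. The chosen plan builds the repeat once and spends one step on the union.

**Alternative 2:** three components around ring C.
- 3-Methoxy-o-quinone A5 would take up the inner phenol A4 (rings A–B) at C5, be re-oxidised, and then take up 11 at C4.
- A4 has a 2,6-dimethoxyphenol OH, a type the coupling/oxidation cycle never produces, so it needs its own synthesis.
- The first addition asks a di-ortho-substituted phenoxide to choose between two free carbons of A5. Two quinone stages are needed, and the second is the chosen key step anyway.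
- The chosen plan makes the C1–O–ring B bond by the ordinary iteration and uses the quinone once.

**Alternative 3:** protecting-group-free oxidative dimerisation of the free trimer A6 with a one-electron oxidant or an oxidase.
- It is the shortest route on paper.
- A6 carries both reacting functions and seven OH in each molecule, so the dimer can react again.
- Ring A is a phloroglucinol that couples through carbon.
- The hydroxy-o-quinone of a free pyrogallol is a vinylogous acid that is lost to benzotropolone-type chemistry.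
- Nothing in A6 controls any of this. Two trivial steps (MeI, H2) in the chosen plan assign the two roles.

Key step: step 9

Assumption: the SMILES has no stereocentre and the diaryl ether bonds rotate freely, so the target is achiral and "single enantiomer" has no consequence for the route.

## Route

Step 1
Reactants: 1 3,4-dihydroxy-5-methoxybenzaldehyde (5-hydroxyvanillin)
Product: 2 3,4-bis(benzyloxy)-5-methoxybenzaldehyde
Conditions: BnBr, K2CO3, DMF, 60 °C
Reagents that add atoms: benzyl bromide, BrCc1ccccc1
Why: Williamson etherification of both phenols; the aldehyde is not enolisable and is untouched.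

Step 2
Reactants: 2 3,4-bis(benzyloxy)-5-methoxybenzaldehyde
Product: 4 3,4-bis(benzyloxy)-5-methoxyphenol, via aryl formate 3 (not isolated)
Conditions: mCPBA, NaHCO3, CH2Cl2, 0 °C to rt; then K2CO3 (cat.), MeOH, rt
Reagents that add atoms: mCPBA, OOC(=O)c1cccc(Cl)c1
Why: Baeyer–Villiger (Dakin-type) oxidation; the trialkoxyaryl group migrates in preference to H, and the formate is cleaved by methanolysis, as for 3,4,5-trialkoxybenzaldehydes in general.

Step 3
Reactants: 4 3,4-bis(benzyloxy)-5-methoxyphenol; 5 4-bromo-3,5-dimethoxybenzaldehyde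
Product: 6 4-[3,4-bis(benzyloxy)-5-methoxyphenoxy]-3,5-dimethoxybenzaldehyde
Conditions: CuI (cat.), picolinic acid (cat.), K3PO4, DMSO, 90 °C
Reagents that add atoms: none
Why: Ullmann-type copper-catalysed C–O coupling; the para-formyl group activates the C–Br between two methoxy groups and the phenol is unhindered (two ortho H).

Step 4
Reactants: 6 4-[3,4-bis(benzyloxy)-5-methoxyphenoxy]-3,5-dimethoxybenzaldehyde
Product: 8 4-[3,4-bis(benzyloxy)-5-methoxyphenoxy]-3,5-dimethoxyphenol, via aryl formate 7 (not isolated)
Conditions: mCPBA, NaHCO3, CH2Cl2, 0 °C to rt; then K2CO3 (cat.), MeOH, rt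
Reagents that add atoms: mCPBA, OOC(=O)c1cccc(Cl)c1
Why: Baeyer–Villiger oxidation of a 4-aryloxy-3,5-dimethoxybenzaldehyde (electron-rich migrating aryl) and formate methanolysis; this frees the outer OH for the next coupling.

Step 5
Reactants: 8 4-[3,4-bis(benzyloxy)-5-methoxyphenoxy]-3,5-dimethoxyphenol; 5 4-bromo-3,5-dimethoxybenzaldehyde
Product: 9 4-{4-[3,4-bis(benzyloxy)-5-methoxyphenoxy]-3,5-dimethoxyphenoxy}-3,5-dimethoxybenzaldehyde
Conditions: CuI (cat.), picolinic acid (cat.), K3PO4, DMSO, 90 °C
Reagents that add atoms: none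
Why: second Ullmann-type C–O coupling of the same kind as step 3; the nucleophile is again an outer phenol with two ortho H.

Step 6
Reactants: 9 4-{4-[3,4-bis(benzyloxy)-5-methoxyphenoxy]-3,5-dimethoxyphenoxy}-3,5-dimethoxybenzaldehyde
Product: 11 4-{4-[3,4-bis(benzyloxy)-5-methoxyphenoxy]-3,5-dimethoxyphenoxy}-3,5-dimethoxyphenol, via aryl formate 10 (not isolated)
Conditions: mCPBA, NaHCO3, CH2Cl2, 0 °C to rt; then K2CO3 (cat.), MeOH, rt
Reagents that add atoms: mCPBA, OOC(=O)c1cccc(Cl)c1
Why: Baeyer–Villiger oxidation and formate methanolysis as in steps 2 and 4; 11 is the common trimer and the nucleophile of the key step.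

Step 7
Reactants: 11 4-{4-[3,4-bis(benzyloxy)-5-methoxyphenoxy]-3,5-dimethoxyphenoxy}-3,5-dimethoxyphenol
Product: 12 1,2-bis(benzyloxy)-5-[2,6-dimethoxy-4-(2,4,6-trimethoxyphenoxy)phenoxy]-3-methoxybenzene
Conditions: MeI, K2CO3, acetone, reflux
Reagents that add atoms: iodomethane, CI
Why: Williamson methylation of the only free phenol, so that ring A cannot act as a nucleophile in step 9.

Step 8
Reactants: 12 1,2-bis(benzyloxy)-5-[2,6-dimethoxy-4-(2,4,6-trimethoxyphenoxy)phenoxy]-3-methoxybenzene
Product: 13 5-[2,6-dimethoxy-4-(2,4,6-trimethoxyphenoxy)phenoxy]-3-methoxybenzene-1,2-diol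
Conditions: H2 (1 atm), Pd/C, EtOAc–MeOH, rt; filtered and used under Ar
Reagents that add atoms: none
Why: hydrogenolysis of the two benzyl ethers; methyl and diaryl ethers are inert, so only the ring C catechol is freed.

Step 9
Reactants: 13 5-[2,6-dimethoxy-4-(2,4,6-trimethoxyphenoxy)phenoxy]-3-methoxybenzene-1,2-diol; 11 4-{4-[3,4-bis(benzyloxy)-5-methoxyphenoxy]-3,5-dimethoxyphenoxy}-3,5-dimethoxyphenol
Product: 15 4-(4-{4-[3,4-bis(benzyloxy)-5-methoxyphenoxy]-3,5-dimethoxyphenoxy}-3,5-dimethoxyphenoxy)-5-[2,6-dimethoxy-4-(2,4,6-trimethoxyphenoxy)phenoxy]-3-methoxybenzene-1,2-diol, via o-quinone 14 (not isolated)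
Conditions: 13, Ag2O, Na2SO4, CH2Cl2, 0 °C, filtered under Ar; filtrate added slowly to 11 (slight excess), Cs2CO3 (cat.), MeCN, −30 °C to 0 °C; AcOH quench
Reagents that add atoms: none
Why: Ag2O dehydrogenates the only free catechol (ring C of 13) to o-quinone 14 without any nucleophile, so the C1–O–ring B bond para to C4–OH is never placed on a ketal carbon, and rings A and B (all methyl) and ring F of 11 (benzyl, methyl) cannot become quinones. The caesium phenoxide of 11 then adds through oxygen to C6 of 14, the free β-carbon of the C4 carbonyl (the carbonyl that receives no vinylogous-ester donation from the C1 aryloxy group), and enolisation restores the aromatic catechol 15, which makes the C–H addition irreversible. This is the oxa-Michael addition of a phenol to an o-quinone, the reaction type by which alcohols and phenols are added to catechol- and gallate-derived o-quinones and their monoketals to give highly oxygenated aryl ethers; it copies the presumed biosynthetic C–O coupling. No ring is closed and no stereocentre is formed. O- over C-attack of the ambident phenoxide is favoured by the caesium salt in a polar aprotic solvent at low temperature, under kinetic control. Selectivity between the two free carbons of ring C is not needed: addition at C2 instead of C6 would only change which pyrogallol oxygen carries the methyl group, and both adducts end as the same compound after step 11. Attack at C1 (ipso to the ring B aryloxy group) is a reversible addition–elimination and is the main competitor; slow addition of 14 to a slight excess of phenoxide keeps the quinone concentration low and also limits dehydrogenation of 15 by unreacted 14.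

Step 10
Reactants: 15 4-(4-{4-[3,4-bis(benzyloxy)-5-methoxyphenoxy]-3,5-dimethoxyphenoxy}-3,5-dimethoxyphenoxy)-5-[2,6-dimethoxy-4-(2,4,6-trimethoxyphenoxy)phenoxy]-3-methoxybenzene-1,2-diol
Product: 16 4-(4-{4-[3,4-dihydroxy-5-methoxyphenoxy]-3,5-dimethoxyphenoxy}-3,5-dimethoxyphenoxy)-5-[2,6-dimethoxy-4-(2,4,6-trimethoxyphenoxy)phenoxy]-3-methoxybenzene-1,2-diol
Conditions: H2 (1 atm), Pd/C, THF–MeOH, rt; filtered under Ar
Reagents that add atoms: none
Why: hydrogenolysis of the two ring F benzyl ethers; doing this before the Lewis acid step avoids Friedel–Crafts benzylation of the electron-rich rings.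

Step 11
Reactants: 16 4-(4-{4-[3,4-dihydroxy-5-methoxyphenoxy]-3,5-dimethoxyphenoxy}-3,5-dimethoxyphenoxy)-5-[2,6-dimethoxy-4-(2,4,6-trimethoxyphenoxy)phenoxy]-3-methoxybenzene-1,2-diol
Product: 17 4-{3,5-dihydroxy-4-[3,5-dihydroxy-4-(3,4,5-trihydroxyphenoxy)phenoxy]phenoxy}-5-[2,6-dihydroxy-4-(2,4,6-trihydroxyphenoxy)phenoxy]benzene-1,2,3-triol (target)
Conditions: BBr3 (excess), CH2Cl2, −78 °C to rt; degassed MeOH then H2O, under Ar
Reagents that add atoms: none
Why: Lewis-acid cleavage of all eleven aryl methyl ethers (bromide attacks the methyl of the boron-complexed ether); diaryl ethers offer no SN2 carbon and stay intact.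

## Compound list

1 | 3,4-dihydroxy-5-methoxybenzaldehyde | O=Cc1cc(O)c(O)c(OC)c1 | starting material
2 | 3,4-bis(benzyloxy)-5-methoxybenzaldehyde | O=Cc1cc(OCc2ccccc2)c(OCc2ccccc2)c(OC)c1 | intermediate
3 | 3,4-bis(benzyloxy)-5-methoxyphenyl formate | O=COc1cc(OCc2ccccc2)c(OCc2ccccc2)c(OC)c1 | intermediate (not isolated)
4 | 3,4-bis(benzyloxy)-5-methoxyphenol | Oc1cc(OCc2ccccc2)c(OCc2ccccc2)c(OC)c1 | intermediate
5 | 4-bromo-3,5-dimethoxybenzaldehyde | O=Cc1cc(OC)c(Br)c(OC)c1 | starting material
6 | 4-[3,4-bis(benzyloxy)-5-methoxyphenoxy]-3,5-dimethoxybenzaldehyde | O=Cc1cc(OC)c(Oc2cc(OCc3ccccc3)c(OCc3ccccc3)c(OC)c2)c(OC)c1 | intermediate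
7 | 4-[3,4-bis(benzyloxy)-5-methoxyphenoxy]-3,5-dimethoxyphenyl formate | O=COc1cc(OC)c(Oc2cc(OCc3ccccc3)c(OCc3ccccc3)c(OC)c2)c(OC)c1 | intermediate (not isolated)
8 | 4-[3,4-bis(benzyloxy)-5-methoxyphenoxy]-3,5-dimethoxyphenol | Oc1cc(OC)c(Oc2cc(OCc3ccccc3)c(OCc3ccccc3)c(OC)c2)c(OC)c1 | intermediate
9 | 4-{4-[3,4-bis(benzyloxy)-5-methoxyphenoxy]-3,5-dimethoxyphenoxy}-3,5-dimethoxybenzaldehyde | O=Cc1cc(OC)c(Oc2cc(OC)c(Oc3cc(OCc4ccccc4)c(OCc4ccccc4)c(OC)c3)c(OC)c2)c(OC)c1 | intermediate
10 | 4-{4-[3,4-bis(benzyloxy)-5-methoxyphenoxy]-3,5-dimethoxyphenoxy}-3,5-dimethoxyphenyl formate | O=COc1cc(OC)c(Oc2cc(OC)c(Oc3cc(OCc4ccccc4)c(OCc4ccccc4)c(OC)c3)c(OC)c2)c(OC)c1 | intermediate (not isolated)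
11 | 4-{4-[3,4-bis(benzyloxy)-5-methoxyphenoxy]-3,5-dimethoxyphenoxy}-3,5-dimethoxyphenol (common trimer, nucleophile) | Oc1cc(OC)c(Oc2cc(OC)c(Oc3cc(OCc4ccccc4)c(OCc4ccccc4)c(OC)c3)c(OC)c2)c(OC)c1 | intermediate
12 | 1,2-bis(benzyloxy)-5-[2,6-dimethoxy-4-(2,4,6-trimethoxyphenoxy)phenoxy]-3-methoxybenzene | COc1cc(OC)c(Oc2cc(OC)c(Oc3cc(OCc4ccccc4)c(OCc4ccccc4)c(OC)c3)c(OC)c2)c(OC)c1 | intermediate
13 | 5-[2,6-dimethoxy-4-(2,4,6-trimethoxyphenoxy)phenoxy]-3-methoxybenzene-1,2-diol | COc1cc(OC)c(Oc2cc(OC)c(Oc3cc(O)c(O)c(OC)c3)c(OC)c2)c(OC)c1 | intermediate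
14 | 5-[2,6-dimethoxy-4-(2,4,6-trimethoxyphenoxy)phenoxy]-3-methoxycyclohexa-3,5-diene-1,2-dione (o-quinone, electrophile) | COC1=CC(Oc2c(OC)cc(Oc3c(OC)cc(OC)cc3OC)cc2OC)=CC(=O)C1=O | intermediate (not isolated)
15 | 4-(4-{4-[3,4-bis(benzyloxy)-5-methoxyphenoxy]-3,5-dimethoxyphenoxy}-3,5-dimethoxyphenoxy)-5-[2,6-dimethoxy-4-(2,4,6-trimethoxyphenoxy)phenoxy]-3-methoxybenzene-1,2-diol | Oc1cc(Oc2c(OC)cc(Oc3c(OC)cc(OC)cc3OC)cc2OC)c(Oc4cc(OC)c(Oc5cc(OC)c(Oc6cc(OCc7ccccc7)c(OCc7ccccc7)c(OC)c6)c(OC)c5)c(OC)c4)c(OC)c1O | intermediate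
16 | 4-(4-{4-[3,4-dihydroxy-5-methoxyphenoxy]-3,5-dimethoxyphenoxy}-3,5-dimethoxyphenoxy)-5-[2,6-dimethoxy-4-(2,4,6-trimethoxyphenoxy)phenoxy]-3-methoxybenzene-1,2-diol | Oc1cc(Oc2c(OC)cc(Oc3c(OC)cc(OC)cc3OC)cc2OC)c(Oc4cc(OC)c(Oc5cc(OC)c(Oc6cc(O)c(O)c(OC)c6)c(OC)c5)c(OC)c4)c(OC)c1O | intermediate
17 | 4-{3,5-dihydroxy-4-[3,5-dihydroxy-4-(3,4,5-trihydroxyphenoxy)phenoxy]phenoxy}-5-[2,6-dihydroxy-4-(2,4,6-trihydroxyphenoxy)phenoxy]benzene-1,2,3-triol | Oc1cc(O)c(Oc2cc(O)c(Oc3cc(O)c(O)c(O)c3Oc3cc(O)c(Oc4cc(O)c(Oc5cc(O)c(O)c(O)c5)c(O)c4)c(O)c3)c(O)c2)c(O)c1 | target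

## Step count and risk

Total steps: 11. Longest linear sequence: 11 (1 → 2 → 4 → 6 → 8 → 9 → 11 → 12 → 13 → 15 → 16 → 17); both halves of the target come from the one intermediate 11.

**Step 9 (key step).** Four processes may go wrong:
- ether exchange at C1 of the quinone (addition–elimination that swaps the ring B aryloxy group for the incoming phenoxide instead of adding at a C–H carbon);
- carbon attack of the phenoxide through the ortho positions of ring D;
- hetero-Diels–Alder self-dimerisation of the o-quinone;
- hydrogen transfer from the product catechol to unreacted quinone followed by a second addition (an ascorbic acid or dithionite wash would return over-oxidised product to the catechol).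

Fallback, setting out from 13 (through its quinone 14) and 11 and returning at 17:
- The quinone solution is treated with HBr in AcOH/CH2Cl2 at 0 °C. This classical hydrohalogenation of a quinone should brominate ring C only, because only that ring is quinonoid, giving the bromocatechol F1.
- Methylation (MeI, K2CO3, acetone) gives the aryl bromide F2. It is the same compound whichever free carbon took the bromide, since ring C then carries three methoxy groups.
- Copper-catalysed Ullmann coupling of F2 with 11 (CuI, picolinic acid, K3PO4, DMSO, 110 °C) gives the fully protected hexamer F3.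
- Hydrogenolysis (H2, Pd/C) gives the ring F catechol F4, and BBr3 as in step 11 gives 17.

**Step 5 (and, to a lesser degree, step 3).** Activation of the C–Br between two methoxy groups may be slow, so that protodebromination of 5 or base-induced loss of the aldehyde outruns the coupling; this is more likely with the larger phenol 8. Fallback, setting out from 8 and returning at 9: metal-free aryl transfer from a diaryliodonium salt.
- The salt F5, (4-formyl-2,6-dimethoxyphenyl)(2,4,6-trimethoxyphenyl)iodonium tosylate, is made from 4-iodo-3,5-dimethoxybenzaldehyde (mCPBA, TsOH, then 1,3,5-trimethoxybenzene).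
- F5 is treated with the potassium phenoxide of 8 (K2CO3 or t-BuOK, THF/toluene, rt to 50 °C).
- Ligand coupling at iodine should transfer the less electron-rich formyl-bearing aryl group and leave the trimethoxyphenyl group on iodine; this kind of coupling tolerates di-ortho substitution.

**Step 11.** Cleavage may stall at partly methylated boron chelates as they precipitate, and the free pentadecaol may be lost to air oxidation during isolation. Fallback, setting out from 16 and returning at 17:
- The crude demethylation product is acetylated without purification (Ac2O, pyridine, Ar) to the pentadecaacetate F6, which is stable and can be chromatographed.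
- Incompletely demethylated fractions are resubmitted to BBr3.
- Pure F6 is deacetylated with HCl in degassed MeOH (generated from AcCl) to give 17 without exposure to base.

## Further compounds

F1 | step 9 | 4-bromo-5-[2,6-dimethoxy-4-(2,4,6-trimethoxyphenoxy)phenoxy]-3-methoxybenzene-1,2-diol | Oc1cc(Oc2c(OC)cc(Oc3c(OC)cc(OC)cc3OC)cc2OC)c(Br)c(OC)c1O
F2 | step 9 | 2-bromo-1-[2,6-dimethoxy-4-(2,4,6-trimethoxyphenoxy)phenoxy]-3,4,5-trimethoxybenzene | COc1cc(Oc2c(OC)cc(Oc3c(OC)cc(OC)cc3OC)cc2OC)c(Br)c(OC)c1OC
F3 | step 9 | 1-[2,6-dimethoxy-4-(2,4,6-trimethoxyphenoxy)phenoxy]-2-(4-{4-[3,4-bis(benzyloxy)-5-methoxyphenoxy]-3,5-dimethoxyphenoxy}-3,5-dimethoxyphenoxy)-3,4,5-trimethoxybenzene | COc1cc(Oc2c(OC)cc(Oc3c(OC)cc(OC)cc3OC)cc2OC)c(Oc4cc(OC)c(Oc5cc(OC)c(Oc6cc(OCc7ccccc7)c(OCc7ccccc7)c(OC)c6)c(OC)c5)c(OC)c4)c(OC)c1OC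
F4 | step 9 | 5-[4-(4-{6-[2,6-dimethoxy-4-(2,4,6-trimethoxyphenoxy)phenoxy]-2,3,4-trimethoxyphenoxy}-2,6-dimethoxyphenoxy)-2,6-dimethoxyphenoxy]-3-methoxybenzene-1,2-diol | COc1cc(Oc2c(OC)cc(Oc3c(OC)cc(OC)cc3OC)cc2OC)c(Oc4cc(OC)c(Oc5cc(OC)c(Oc6cc(O)c(O)c(OC)c6)c(OC)c5)c(OC)c4)c(OC)c1OC
F5 | step 5 | (4-formyl-2,6-dimethoxyphenyl)(2,4,6-trimethoxyphenyl)iodonium 4-methylbenzenesulfonate | O=Cc1cc(OC)c([I+]c2c(OC)cc(OC)cc2OC)c(OC)c1.Cc1ccc(cc1)S(=O)(=O)[O-]
F6 | step 11 | pentadecaacetate of 17 (every OH as OAc) | CC(=O)Oc1cc(OC(C)=O)c(Oc2cc(OC(C)=O)c(Oc3cc(OC(C)=O)c(OC(C)=O)c(OC(C)=O)c3Oc3cc(OC(C)=O)c(Oc4cc(OC(C)=O)c(Oc5cc(OC(C)=O)c(OC(C)=O)c(OC(C)=O)c5)c(OC(C)=O)c4)c(OC(C)=O)c3)c(OC(C)=O)c2)c(OC(C)=O)c1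
A1 | alternative 1 | 5-(benzyloxy)-4-bromo-2,3-dimethoxybenzaldehyde | O=Cc1cc(OCc2ccccc2)c(Br)c(OC)c1OC
A2 | alternative 1 | 4-[3,5-dimethoxy-4-(3,4,5-trimethoxyphenoxy)phenoxy]-3,5-dimethoxyphenol | Oc1cc(OC)c(Oc2cc(OC)c(Oc3cc(OC)c(OC)c(OC)c3)c(OC)c2)c(OC)c1
A3 | alternative 1 | pentadeca-O-methyl ether of 17 | COc1cc(OC)c(Oc2cc(OC)c(Oc3cc(OC)c(OC)c(OC)c3Oc3cc(OC)c(Oc4cc(OC)c(Oc5cc(OC)c(OC)c(OC)c5)c(OC)c4)c(OC)c3)c(OC)c2)c(OC)c1
A4 | alternative 2 | 2,6-dimethoxy-4-(2,4,6-trimethoxyphenoxy)phenol | Oc1c(OC)cc(Oc2c(OC)cc(OC)cc2OC)cc1OC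
A5 | alternative 2 | 3-methoxycyclohexa-3,5-diene-1,2-dione | COC1=CC=CC(=O)C1=O
A6 | alternative 3 | 5-[2,6-dihydroxy-4-(2,4,6-trihydroxyphenoxy)phenoxy]benzene-1,2,3-triol | Oc1cc(O)c(Oc2cc(O)c(Oc3cc(O)c(O)c(O)c3)c(O)c2)c(O)c1
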